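## Retrosynthetic overview

1. Feature (isoflavan numbering, primes for ring B): C4 sits on C4a, which is ortho to C8a (the carbon bearing O1) and para to C7–O. Ring A can therefore be unmasked as an ortho-quinone methide whose electrophilic C4 and nucleophilic O1 are the two ring C atoms that must bond to C3 and C2.
2. Endgame: the O1–C2 ether of ring C goes back (Mitsunobu) to a phenol alcohol, and this goes back to the (3S)-3-aryl-3,4-dihydrocoumarin by lactone reduction. The silyl groups on O7 and O2' are removed last.
3. Key disconnection: C3–C4 and O1–C2 of the lactone are made together by an isothiourea-catalysed Michael addition–lactonisation (formal 4+2). The partners are the ring A quinone methide (from a 2-(tosylmethyl)phenol) and the ammonium enolate of the ring B arylacetic acid.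
4. Both fragments come from 2,4-dihydroxybenzaldehyde. C3 prenylation, 4-O-silylation, reduction and sulfinic acid exchange give the ring A sulfone. Prenal annulation, O-silylation, Wittig one-carbon homologation and oxidation give the ring B acid.
5. Ring order: the pyran ring fused to ring B is formed first, ring C is formed as the lactone in the key step, and ring C is then reopened and reclosed as the cyclic ether.

Key step: step 10

Assumption: the target SMILES corresponds to 3S, and the accepted model for isothiourea ammonium enolates (Z enolate, O···S contact, attack anti to the pseudoaxial C2 phenyl group) assigns the 3S lactone to (2R,3S)-HyperBTM, that is (2R,3S)-3-isopropyl-2-phenyl-3,4-dihydro-2H-benzo[4,5]thiazolo[3,2-a]pyrimidine; both antipodes are commercial, so the sense of induction would be confirmed at the lactone stage.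

## Route

**Step 1**
Reactants: 1 2,4-dihydroxybenzaldehyde; 2 1-bromo-3-methylbut-2-ene (prenyl bromide)
Product: 3 2,4-dihydroxy-3-(3-methylbut-2-en-1-yl)benzaldehyde
Conditions: KOH, H2O, 0 °C to rt; then aq HCl, chromatography
Reagents that add atoms: none
Why: C-allylation of an ambident resorcinolate, in which water solvates the phenoxide oxygens so that the soft allylic bromide is taken by C3, the most electron-rich carbon flanked by both oxygens, and the accompanying O-prenyl and C5 isomers are removed by chromatography.

**Step 2**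
Reactants: 3 2,4-dihydroxy-3-(3-methylbut-2-en-1-yl)benzaldehyde
Product: 4 4-(tert-butyldimethylsilyloxy)-2-hydroxy-3-(3-methylbut-2-en-1-yl)benzaldehyde
Conditions: TBSCl (1.05 equiv), imidazole, CH2Cl2, 0 °C
Reagents that add atoms: tert-butyldimethylsilyl chloride (TBSCl), CC(C)(C)[Si](C)(C)Cl
Why: Regioselective O-silylation, because the 2-OH is hydrogen-bonded to the formyl oxygen and is much less nucleophilic, so one equivalent of silyl chloride goes to the 4-OH (the later O7).

**Step 3**
Reactants: 4 4-(tert-butyldimethylsilyloxy)-2-hydroxy-3-(3-methylbut-2-en-1-yl)benzaldehyde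
Product: 5 3-(tert-butyldimethylsilyloxy)-6-(hydroxymethyl)-2-(3-methylbut-2-en-1-yl)phenol
Conditions: NaBH4, THF–EtOH, 0 °C; used without purification
Reagents that add atoms: none
Why: Borohydride reduction of the aldehyde to the salicyl alcohol is fast at 0 °C and leaves the aryl silyl ether and the prenyl alkene untouched.

**Step 4**
Reactants: 5 3-(tert-butyldimethylsilyloxy)-6-(hydroxymethyl)-2-(3-methylbut-2-en-1-yl)phenol
Product: 6 3-(tert-butyldimethylsilyloxy)-2-(3-methylbut-2-en-1-yl)-6-(tosylmethyl)phenol (ring A sulfone)
Conditions: p-TolSO2H (freshly liberated from its sodium salt, 1.5 equiv), CH2Cl2 (dilute), 0 °C to rt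
Reagents that add atoms: p-toluenesulfinic acid, Cc1ccc(cc1)S(=O)O
Why: SN1-type benzylic substitution through the protonated quinone methide, in which the cation is stabilised by the ortho OH and the para silyloxy group and is captured at sulfur to give the thermodynamically favoured sulfone, the sulfinic acid being acidic enough to ionise the alcohol but too weak to cyclise the prenyl phenol.

**Step 5**
Reactants: 1 2,4-dihydroxybenzaldehyde; 7 3-methylbut-2-enal (prenal)
Product: 8 5-hydroxy-2,2-dimethyl-2H-chromene-6-carbaldehyde
Conditions: ethylenediammonium diacetate (10 mol%), toluene, reflux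
Reagents that add atoms: none
Why: Knoevenagel-type condensation followed by oxa-6π electrocyclisation (formal 3+3 chromene annulation), in which C3 between the two oxygens attacks the iminium-activated enal and the unchelated 4-OH closes the pyran to give the angular 5-hydroxy-6-formyl chromene.

**Step 6**
Reactants: 8 5-hydroxy-2,2-dimethyl-2H-chromene-6-carbaldehyde
Product: 9 2,2-dimethyl-5-(triisopropylsilyloxy)-2H-chromene-6-carbaldehyde
Conditions: TIPSOTf, 2,6-lutidine, CH2Cl2, 0 °C to rt
Reagents that add atoms: triisopropylsilyl trifluoromethanesulfonate (TIPSOTf), CC(C)[Si](OS(=O)(=O)C(F)(F)F)(C(C)C)C(C)C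
Why: O-silylation with the silyl triflate overcomes the hydrogen bond and the two flanking groups of this phenol (the later O2'), and the bulky group is chosen because it must resist phenoxide and alkoxide and must not migrate to the C2 oxygen in steps 10 to 12.

**Step 7**
Reactants: 9 2,2-dimethyl-5-(triisopropylsilyloxy)-2H-chromene-6-carbaldehyde
Product: 10 6-(2-methoxyethenyl)-2,2-dimethyl-5-(triisopropylsilyloxy)-2H-chromene (E/Z mixture)
Conditions: Ph3P(CH2OMe)Cl, KOt-Bu, THF, 0 °C; then 9, 0 °C to rt
Reagents that add atoms: (methoxymethyl)triphenylphosphonium chloride, COC[P+](c1ccccc1)(c1ccccc1)c1ccccc1.[Cl-]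
Why: Wittig olefination with the small unstabilised methoxymethylidene ylide adds the future C2 carbon, and the alkene geometry is irrelevant because both isomers hydrolyse to the same aldehyde.

**Step 8**
Reactants: 10 6-(2-methoxyethenyl)-2,2-dimethyl-5-(triisopropylsilyloxy)-2H-chromene
Product: 11 2-[2,2-dimethyl-5-(triisopropylsilyloxy)-2H-chromen-6-yl]acetaldehyde
Conditions: aq HCl (2 M), THF, 40 °C
Reagents that add atoms: water, O
Why: Acid hydrolysis of the enol ether (C-protonation, hydration of the oxocarbenium ion, loss of methanol) unmasks the arylacetaldehyde, while aryl TIPS ethers and 2,2-dimethylchromenes tolerate dilute aqueous acid.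

**Step 9**
Reactants: 11 2-[2,2-dimethyl-5-(triisopropylsilyloxy)-2H-chromen-6-yl]acetaldehyde
Product: 12 2-[2,2-dimethyl-5-(triisopropylsilyloxy)-2H-chromen-6-yl]acetic acid (ring B acid)
Conditions: NaClO2, NaH2PO4, 2-methylbut-2-ene (excess), t-BuOH–H2O, 0 °C to rt
Reagents that add atoms: sodium chlorite, [Na+].[O-]Cl=O
Why: Pinnick oxidation converts the enolisable aldehyde into the acid under buffered conditions, and the excess 2-methylbut-2-ene consumes hypochlorous acid before it can chlorinate the chromene or the electron-rich arene.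

**Step 10**
Reactants: 12 2-[2,2-dimethyl-5-(triisopropylsilyloxy)-2H-chromen-6-yl]acetic acid (1.3 equiv); 6 3-(tert-butyldimethylsilyloxy)-2-(3-methylbut-2-en-1-yl)-6-(tosylmethyl)phenol
Product: 15 (3S)-7-(tert-butyldimethylsilyloxy)-3-[2,2-dimethyl-5-(triisopropylsilyloxy)-2H-chromen-6-yl]-8-(3-methylbut-2-en-1-yl)chroman-2-one, via pivalic mixed anhydride 13 (not isolated), via ortho-quinone methide 14 (not isolated)
Conditions: t-BuCOCl, i-Pr2NEt, CH2Cl2, 0 °C; then (2R,3S)-HyperBTM (10 mol%), i-Pr2NEt, 6 added by syringe pump, −20 °C; cold aqueous work-up, crude product used at once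
Reagents that add atoms: none
Why: The isothiourea is N-acylated by 13 and pivalate removes the alpha proton to give the Z ammonium enolate, held coplanar with the catalyst by a 1,5 O···S contact, while i-Pr2NEt deprotonates 6 and the phenoxide expels p-toluenesulfinate (helped by the C7 silyloxy group para to C4a) to release 14 at low concentration. The enolate carbon adds to the exocyclic C4 methylene of 14 (Michael addition, C3–C4), ring A rearomatises, and the C8a phenoxide attacks the acyl isothiouronium carbon in a 6-exo-trig acyl substitution (O1–C2) that closes ring C and frees the catalyst, a formal 4+2 annulation overall. The closest known reaction type is the isothiourea-catalysed Michael addition–lactonisation of arylacetic acids with ortho-quinone methides generated in situ from 2-(sulfonylmethyl)phenols, which gives 3,4-dihydrocoumarins. C3 is the only new stereocentre and, because C4 is an unsubstituted CH2, it is decided by the enolate face alone: the pseudoaxial C2 phenyl group of (2R,3S)-HyperBTM covers one face and C4 bonds to the open one, which corresponds to 3S. The step needs chemoselectivity for enolate capture of 14 over its self-dimerisation, over O-acylation of 6 and over cycloaddition with the prenyl or chromene alkenes; slow addition of 6 to an excess of 13, the two ortho substituents that shield the phenol of 6 and the far higher nucleophilicity of the enolate compared with unactivated alkenes at −20 °C secure it, and the regiochemistry is inherent because 14 offers only C4 as electrophilic carbon and O1 as nucleophile. The C3–H of 15 is acidic, so a hindered amine base, low temperature and reduction of the crude lactone without delay are used to keep the configuration.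

**Step 11**
Reactants: 15 (3S)-7-(tert-butyldimethylsilyloxy)-3-[2,2-dimethyl-5-(triisopropylsilyloxy)-2H-chromen-6-yl]-8-(3-methylbut-2-en-1-yl)chroman-2-one
Product: 16 3-(tert-butyldimethylsilyloxy)-6-{(2S)-2-[2,2-dimethyl-5-(triisopropylsilyloxy)-2H-chromen-6-yl]-3-hydroxypropyl}-2-(3-methylbut-2-en-1-yl)phenol
Conditions: LiBH4, THF, 0 °C
Reagents that add atoms: none
Why: Borohydride reduction of an activated aryl lactone, in which hydride opens the ester and the transient alpha-aryl aldehyde is reduced faster than it enolises, so C3 keeps its configuration while the silyl ethers and the hindered di- and trisubstituted alkenes are left alone at 0 °C.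

**Step 12**
Reactants: 16 3-(tert-butyldimethylsilyloxy)-6-{(2S)-2-[2,2-dimethyl-5-(triisopropylsilyloxy)-2H-chromen-6-yl]-3-hydroxypropyl}-2-(3-methylbut-2-en-1-yl)phenol
Product: 17 (3S)-7-(tert-butyldimethylsilyloxy)-3-[2,2-dimethyl-5-(triisopropylsilyloxy)-2H-chromen-6-yl]-8-(3-methylbut-2-en-1-yl)chroman
Conditions: PPh3, diisopropyl azodicarboxylate (DIAD), THF, 0 °C to rt
Reagents that add atoms: none
Why: Intramolecular Mitsunobu etherification, in which the only free phenol (C8a–OH) displaces the activated primary C2 oxygen in a 6-exo-tet closure that recloses ring C without touching C3, the competing 2'-oxygen being blocked by TIPS.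

**Step 13**
Reactants: 17 (3S)-7-(tert-butyldimethylsilyloxy)-3-[2,2-dimethyl-5-(triisopropylsilyloxy)-2H-chromen-6-yl]-8-(3-methylbut-2-en-1-yl)chroman
Product: 18 (3S)-3-(5-hydroxy-2,2-dimethyl-2H-chromen-6-yl)-8-(3-methylbut-2-en-1-yl)chroman-7-ol (target)
Conditions: n-Bu4NF, AcOH, THF, 0 °C to rt
Reagents that add atoms: none
Why: Fluoride-induced cleavage of both aryl silyl ethers, with acetic acid buffering the phenoxides, no strong acid present that could cyclise the prenyl phenol, and no acidic hydrogen left at C3.

## Compound list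

1 | 2,4-dihydroxybenzaldehyde | O=Cc1ccc(O)cc1O | starting material
2 | 1-bromo-3-methylbut-2-ene | CC(C)=CCBr | starting material
3 | 2,4-dihydroxy-3-(3-methylbut-2-en-1-yl)benzaldehyde | CC(C)=CCc1c(O)ccc(C=O)c1O | intermediate
4 | 4-(tert-butyldimethylsilyloxy)-2-hydroxy-3-(3-methylbut-2-en-1-yl)benzaldehyde | CC(C)=CCc1c(O[Si](C)(C)C(C)(C)C)ccc(C=O)c1O | intermediate
5 | 3-(tert-butyldimethylsilyloxy)-6-(hydroxymethyl)-2-(3-methylbut-2-en-1-yl)phenol | CC(C)=CCc1c(O[Si](C)(C)C(C)(C)C)ccc(CO)c1O | intermediate
6 | 3-(tert-butyldimethylsilyloxy)-2-(3-methylbut-2-en-1-yl)-6-(tosylmethyl)phenol | CC(C)=CCc1c(O[Si](C)(C)C(C)(C)C)ccc(CS(=O)(=O)c2ccc(C)cc2)c1O | intermediate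
7 | 3-methylbut-2-enal | CC(C)=CC=O | starting material
8 | 5-hydroxy-2,2-dimethyl-2H-chromene-6-carbaldehyde | O=Cc1ccc2c(c1O)C=CC(C)(C)O2 | intermediate
9 | 2,2-dimethyl-5-(triisopropylsilyloxy)-2H-chromene-6-carbaldehyde | O=Cc1ccc2c(c1O[Si](C(C)C)(C(C)C)C(C)C)C=CC(C)(C)O2 | intermediate
10 | 6-(2-methoxyethenyl)-2,2-dimethyl-5-(triisopropylsilyloxy)-2H-chromene (E/Z mixture) | COC=Cc1ccc2c(c1O[Si](C(C)C)(C(C)C)C(C)C)C=CC(C)(C)O2 | intermediate
11 | 2-[2,2-dimethyl-5-(triisopropylsilyloxy)-2H-chromen-6-yl]acetaldehyde | O=CCc1ccc2c(c1O[Si](C(C)C)(C(C)C)C(C)C)C=CC(C)(C)O2 | intermediate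
12 | 2-[2,2-dimethyl-5-(triisopropylsilyloxy)-2H-chromen-6-yl]acetic acid | OC(=O)Cc1ccc2c(c1O[Si](C(C)C)(C(C)C)C(C)C)C=CC(C)(C)O2 | intermediate
13 | pivalic mixed anhydride of acid 12 | CC(C)(C)C(=O)OC(=O)Cc1ccc2c(c1O[Si](C(C)C)(C(C)C)C(C)C)C=CC(C)(C)O2 | intermediate
14 | ortho-quinone methide, 3-(tert-butyldimethylsilyloxy)-6-methylidene-2-(3-methylbut-2-en-1-yl)cyclohexa-2,4-dien-1-one | C=C1C=CC(O[Si](C)(C)C(C)(C)C)=C(CC=C(C)C)C1=O | intermediate
15 | (3S)-7-(tert-butyldimethylsilyloxy)-3-[2,2-dimethyl-5-(triisopropylsilyloxy)-2H-chromen-6-yl]-8-(3-methylbut-2-en-1-yl)chroman-2-one | CC(C)=CCc1c(O[Si](C)(C)C(C)(C)C)ccc2c1OC(=O)[C@H](c1ccc3c(c1O[Si](C(C)C)(C(C)C)C(C)C)C=CC(C)(C)O3)C2 | intermediate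
16 | 3-(tert-butyldimethylsilyloxy)-6-{(2S)-2-[2,2-dimethyl-5-(triisopropylsilyloxy)-2H-chromen-6-yl]-3-hydroxypropyl}-2-(3-methylbut-2-en-1-yl)phenol | CC(C)=CCc1c(O[Si](C)(C)C(C)(C)C)ccc(C[C@H](CO)c2ccc3c(c2O[Si](C(C)C)(C(C)C)C(C)C)C=CC(C)(C)O3)c1O | intermediate
17 | (3S)-7-(tert-butyldimethylsilyloxy)-3-[2,2-dimethyl-5-(triisopropylsilyloxy)-2H-chromen-6-yl]-8-(3-methylbut-2-en-1-yl)chroman | CC(C)=CCc1c(O[Si](C)(C)C(C)(C)C)ccc2c1OC[C@H](c1ccc3c(c1O[Si](C(C)C)(C(C)C)C(C)C)C=CC(C)(C)O3)C2 | intermediate
18 | (3S)-3-(5-hydroxy-2,2-dimethyl-2H-chromen-6-yl)-8-(3-methylbut-2-en-1-yl)chroman-7-ol | CC(C)=CCc1c(O)ccc2c1OC[C@H](c1ccc3c(c1O)C=CC(C)(C)O3)C2 | target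

## Step count and risks

Total step count: 13.
Longest linear sequence: 9 steps (steps 5 to 13, from 1 through 12 to 18).

**Step 10 (key step).**
- What may go wrong:
  - The unsubstituted quinone methide may oligomerise before it is captured.
  - The acyl isothiouronium ion may enolise slowly because of the ortho silyloxy group.
  - The hindered phenol may be O-acylated.
  - Base may erode the configuration at C3 before reduction.
- Fallback: catalyst control is replaced by a stoichiometric oxazolidinone auxiliary on a metal enolate. It sets out from 12 and 6.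
  - Acid 12 is activated as 13 (t-BuCOCl, Et3N, THF) and treated with lithiated (S)-4-benzyloxazolidin-2-one (n-BuLi, THF, −78 °C) to give the N-acyl oxazolidinone F1.
  - The chelated sodium Z enolate of F1 (NaN(SiMe3)2, THF, −78 °C) is combined with the sodium phenoxide of 6 (NaN(SiMe3)2, −78 °C).
  - On warming, the phenoxide sheds sulfinate to give 14. The much more nucleophilic metal enolate captures C4 on the face remote from the benzyl group and gives the imide phenol F2 with the 2S configuration.
  - LiBH4 in THF removes the auxiliary reductively and delivers 16, where the route is rejoined. Any 15 formed by attack of the phenoxide on the imide is reduced to the same 16.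

**Step 4 (sulfone formation).**
- What may go wrong:
  - The very electron-rich salicyl alcohol may self-condense under acid, through Friedel–Crafts attack by C6 of a second molecule.
  - The C8a hydroxyl may cyclise onto the protonated prenyl group.
  - Both processes are aggravated if the sulfinic acid disproportionates to sulfonic acid.
- Fallback: an acid-free route through a Mannich base. It sets out from 4 and bypasses 5.
  - Reductive amination (Me2NH, NaBH(OAc)3, 1,2-dichloroethane) gives the ortho-(dimethylaminomethyl)phenol F3.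
  - MeI in MeCN gives the benzyltrimethylammonium iodide F4.
  - Warming F4 with p-TolSO2Na in MeCN releases trimethylamine and the quinone methide. Sulfinate traps it at sulfur and the route returns at 6.

**Step 1 (C-prenylation).**
- What may go wrong: the regioselectivity of the ambident dianion may be poor, with O-alkylation, attack at C5 and double prenylation.
- Fallback: the prenyl group is delivered from O4 by a sigmatropic shift instead of direct C-alkylation. It sets out from 1.
  - 3-Chloro-3-methylbut-1-yne, K2CO3 and KI in acetone alkylate the unchelated 4-OH to give the propargyl ether F5.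
  - Semi-hydrogenation (H2, Pd/CaCO3 poisoned with Pb(OAc)2, quinoline, EtOAc) gives the 1,1-dimethylallyl ether F6.
  - Heating in N,N-diethylaniline triggers an aromatic Claisen rearrangement with allyl inversion.
  - The rearrangement is directed to C3 by the higher double-bond character of C3–C4 in the chelated salicylaldehyde, and the route returns at 3.

## Further compounds

F1 | step 10 | (4S)-4-benzyl-3-{2-[2,2-dimethyl-5-(triisopropylsilyloxy)-2H-chromen-6-yl]acetyl}oxazolidin-2-one | O=C1OC[C@H](Cc2ccccc2)N1C(=O)Cc1ccc2c(c1O[Si](C(C)C)(C(C)C)C(C)C)C=CC(C)(C)O2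
F2 | step 10 | (4S)-4-benzyl-3-{(2S)-3-[4-(tert-butyldimethylsilyloxy)-2-hydroxy-3-(3-methylbut-2-en-1-yl)phenyl]-2-[2,2-dimethyl-5-(triisopropylsilyloxy)-2H-chromen-6-yl]propanoyl}oxazolidin-2-one | O=C1OC[C@H](Cc2ccccc2)N1C(=O)[C@@H](Cc1ccc(O[Si](C)(C)C(C)(C)C)c(CC=C(C)C)c1O)c1ccc2c(c1O[Si](C(C)C)(C(C)C)C(C)C)C=CC(C)(C)O2
F3 | step 4 | 3-(tert-butyldimethylsilyloxy)-6-[(dimethylamino)methyl]-2-(3-methylbut-2-en-1-yl)phenol | CC(C)=CCc1c(O[Si](C)(C)C(C)(C)C)ccc(CN(C)C)c1O
F4 | step 4 | [4-(tert-butyldimethylsilyloxy)-2-hydroxy-3-(3-methylbut-2-en-1-yl)benzyl]trimethylammonium iodide | CC(C)=CCc1c(O[Si](C)(C)C(C)(C)C)ccc(C[N+](C)(C)C)c1O.[I-]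
F5 | step 1 | 2-hydroxy-4-[(2-methylbut-3-yn-2-yl)oxy]benzaldehyde | C#CC(C)(C)Oc1ccc(C=O)c(O)c1
F6 | step 1 | 2-hydroxy-4-[(2-methylbut-3-en-2-yl)oxy]benzaldehyde | C=CC(C)(C)Oc1ccc(C=O)c(O)c1
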